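6.00% of the solid substrate charged in the cedar run had, over its last 3 readings, left the solid without showing as target; in the larch run that gap was 4.10%.

in all of them: gas 200 mM (held)

| flask | solid substrate | temperature | remark | time |
|---|---|---|---|---|
| cedar | 0.70 M | 32 °C | run made earlier |  |
| larch | 1.1 M | 49 °C | run made earlier |  |
| Saturday's | 0.50 M |  | at 25 °C throughout | 1.0 min |
| Monday's | 0.50 M |  | at 25 °C until 50 s, from then on at 55 °C | 4.0 min |

cedar run (percent of the solid substrate charged)

| time / min | target / % | solid substrate / % |
|---|---|---|
| 0.167 | 0.7 | 94.6 |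
| 0.500 | 0.3 | 93.9 |
| 0.833 | 1.4 | 92.4 |
| 1.33 | 2.5 | 91.3 |
| 2.00 | 5.4 | 89.7 |
| 2.50 | 5.6 | 87.4 |
| 3.00 | 8.1 | 85.8 |

larch run (percent of the solid substrate charged)

| time / s | target / % | solid substrate / % |
|---|---|---|
| 10.0 | 0.1 | 97.1 |
| 15.0 | 1.1 | 96.5 |
| 25.0 | 0.6 | 95.1 |
| 40.0 | 1.8 | 94.1 |
| 50.0 | 2.3 | 94.0 |
| 60.0 | 2.2 | 93.3 |

(standard deviation of a reading: 0.5 percentage points)

- the winner by amount of target, in percent of the solid substrate charged; "neither" if no more than 2 percentage points parts them (Saturday's / Monday's / neither)
- how much target is there at the end, in percent of the solid substrate charged: Saturday's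
- how much target is there at the end, in percent of the solid substrate charged: Monday's

The larch run had the larger charge and the smaller gap. I took the gap for dissolved substrate, a pool of nearly fixed size fed by the solid, so that its share goes inversely with the charge. Carried to the charge of Saturday's and Monday's flasks, the runs give:

from cedar: 8.40%; from larch: 9.02%; mean: 8.71%

I call this mean the hidden share: the fraction of the charge standing dissolved while solid remains.

Target grew from that pool along a roughly straight line, so I let its stream, in fractions of the charge per minute, go with the hidden share. The late slopes read: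

cedar: 0.0309 min⁻¹; larch: 0.0274 min⁻¹

Saturday's flask is cooler than the cedar run, so I used cedar's slope as a ceiling. Monday's hot stretch is hotter than the larch run, so larch's slope served as a floor, counted over the hot stretch of 3.17 min:

Saturday's, below: 4.49%

Monday's, above: 18.5%

So I committed to Monday's as the winner.

The forecast, resting on “a fixed pool”, gave 2.7% for Saturday's, 22% for Monday's and Monday's as the winner.

The flasks gave 1.94% for Saturday's, under my ceiling, and 28.6% for Monday's, over my floor, with Monday's ahead.

    solid substrate ⇌ dissolved substrate, rate k1*(cs1 - [dissolved substrate]) while solid is left; crystals form when [dissolved substrate] > cs1 (solubility = 41.0 mM, k = 0.170 s⁻¹)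
    dissolved substrate + partner → target (k = 0.0280 M⁻¹ s⁻¹, Ea = 51.0 kJ mol⁻¹)
    2 dissolved substrate → side product (k = 0.00790 M⁻¹ s⁻¹, Ea = 64.0 kJ mol⁻¹)
    solid product ⇌ target, rate k4*(cs4 - [target]) while solid is left; crystals form when [target] > cs4 (solubility = 0.160 M, k = 0.490 s⁻¹)
    partner → decomposed reagent (k = 0.00200 s⁻¹, Ea = 92.0 kJ mol⁻¹)
    gas ⇌ partner, rate k6*(csat - [partner]) (kL = 0.0740 s⁻¹)
    partner → decomposition product (k = 3.40 × 10⁻⁶ s⁻¹, Ea = 94.0 kJ mol⁻¹)
    (constants at 25 °C)

At 1.00 min Saturday's flask held 7.92% as dissolved substrate against my hidden share of 8.71%, and that pool was being made at 0.994 times the rate at which it was used, each step taken net: a quasi-steady state. Monday's flask ended with 7.14% dissolved at 4.00 min, and a neighbour like Saturday's but kept at 50 °C held 7.26% at 1.00 min, with its target at 6.43%.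

All runs come from a simulation from invented constants; the scatter is artificial.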